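## The problem

Kanzonol L (24) is an isoflavone. A chromen-4-one (rings A and C) is joined through C3 to an aryl ring B, which carries a 2,2-dimethyl-2H-pyran (ring D) fused across C2′–C3′ through the C2′ oxygen and a free hydroxyl on C4′. Ring A is a fully substituted phloroglucinol nucleus, with hydroxyls on C5 and C7 and 3-methylbut-2-enyl groups on C6 and C8. There is no stereocentre, so every difficulty is one of regiochemistry: which ring B oxygen enters ring D, which ring A carbons receive the prenyl groups, and how C3 is tied to C1′. The styrene-like C3=C4 bond of ring D and the prenyl olefins beside free phenols will not survive strong protic or Lewis acids, hydrogenation or electrophilic oxidants, and C2 of the pyranone is open to hard nucleophiles. The closing steps therefore have to be neutral or mildly basic. The enabling feature is in ring A: the carbon bearing O1 (C8a) and the carbon bearing the C4 carbonyl (C4a) are neighbours, and the C5 oxygen sits directly beside C4a. This is the pattern left when a 3-alkoxyaryne takes a nucleophile at its remote carbon and an electrophile at the carbon next to the alkoxy group. The unit O1–C2=C3–C4 is the enol of an α-formyl arylacetic ester, whose enol oxygen and ester carbon are held cis to each other, so ring A can be delivered as an aryne and ring C closed on it in one operation.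

## Retrosynthesis

**24 from 23.** The last cut is the O–acyl bond of a pivalate on the C4′ oxygen. This phenol has to be masked while ring A is prenylated, and a hindered aryl ester withstands fluoride, dilute acid, zerovalent palladium and heat, then leaves under mild basic methanolysis that harms none of the olefins. The forward step is asked only to spare the pyranone.

**23 from 18.** The C6–CH2 and C8–CH2 bonds are cut. Direct C-alkylation of a 5,7-dihydroxychromone gives O- and over-alkylation. Each prenyl group is instead traced to a 7-O-(2-methylbut-3-en-2-yl) ether that delivers it by a [3,3] shift: 23 from ether 22, 22 from monoprenyl phenol 21, 21 from ether 20, and 20 from diol 18 and carbonate 19. The first shift may go to C6 or C8, but the second cycle fills whichever position is left, so its regiochemistry need not be controlled. Prenyl groups on the aryne itself were rejected: one would flank the carbon to be attacked, and they would complicate the organolithium chemistry of the precursor.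

**18 from 17.** Two methoxymethyl ethers are returned to O5 and O7. Acetals are needed on ring A because they survive n-BuLi and fluoride, help direct the aryne addition, and leave in dilute acid that pivalate and chromene tolerate.

**17 from 6 and 15.** This is the key cut, through O1–C8a and C4–C4a, which removes ring C and separates the molecule into two pieces of similar size. Silyl triflate 6 is the precursor of aryne 16, and enol ester 15 already holds ring B, ring D, C2, C3 and C4. The neighbouring cuts at C3–C1′ (cross-coupling of a 3-halochromone) or C2–C3 (deoxybenzoin route) need a preformed chromone or acylphloroglucinol. This cut needs only phloroglucinol and an arylacetate. The forward reaction must add the enolate oxygen to the aryne carbon remote from the C5 oxygen and then acylate the resulting aryl anion with the ester.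

**15 from 13 and 14.** The C2–C3 bond is cut, removing a formyl group that comes from methyl formate 14. Arylacetate 13 is a simple ester. The formylation must not liberate alkoxide, which would attack the aryl pivalate.

**13 from 12, and 12 from 10 and 11.** Ring D is opened at the C3′–C4 bond and then at the ether O–C bond, leading to aryl propargyl ether 12 and on to phenol 10 and 3-chloro-3-methylbut-1-yne 11. Condensation of a free resorcinol with 3-methylbut-2-enal cannot tell the two oxygens apart. The propargyl ether cascade is directed by the single free ortho position of 10, so only the required chromene can form.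

**10 from 9, 9 from 8, and 8 from 7.** The two phenols of 2,4-dihydroxyphenylacetic acid 7 are told apart by the side chain. Only the ortho hydroxyl can lactonise (8), the remaining one is pivaloylated (9), and methanolysis of the lactone frees the ortho phenol and forms the methyl ester together (10).

**6 from 3, 3 from 2, and 2 from 1.** The C–Si and O–S bonds of 6 are traced through the silyl ether 4 and the lithium phenoxide 5 to bromophenol 3, by the usual O-silylation, retro-Brook shift and triflation sequence. Bromophenol 3 comes from ortho-bromination of 3,5-bis(methoxymethoxy)phenol 2, and 2 from double protection of phloroglucinol 1.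

## Roads not taken

**Alternative 1:** Ring B is cut at C3′–C4′ and C5′–C6′. A pyranopyranone A2 would add the silyl ynol ether A3 across its pyrone diene, and loss of CO2 from the bridged adduct would give the benzoate A1 with ring D already fused.
- Merits: the ring B oxygen pattern follows from the polarisation of diene and ynol ether and not from telling two phenols apart. In regiochemical certainty this is at least as good as the lactone sequence used here.
- Weak points: A1 carries a carboxyl carbon on C1′ where the isoflavone needs a CH2CO2Me or a coupling handle, so several adjustment steps follow. The silyl ether would not survive the fluoride of any aryne step. A2 has to be built first, and the cycloaddition needs heat that ynol ethers and the 2H-pyran tolerate poorly.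
- Comparison: this road solves only ring B and leaves the chromone and the prenyl groups open. The chosen plan sets against it a cheap arylacetic acid whose side chain is already the C3–C4 unit that the key step consumes.

**Alternative 2:** Ring B is cut at C1′–C2′, C2′–C3′ and C4′–C5′. Irradiation of diazoketone A5 would give a vinylketene by Wolff rearrangement. Addition of siloxyalkyne A6, opening of the vinylcyclobutenone and 6π closure would give phenol A4.
- Merits: the step is highly convergent. A4 has the C2′ hydroxyl free, the C4′ oxygen silylated and both ring A prenyl groups in place, so no late C-prenylation is needed and ring D can be closed by oxidative cyclisation onto the only free phenol. In this respect it is better than the chosen plan, which spends four steps on the two prenyl groups.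
- Weak points: the cost moves to A5, a fully substituted diprenylchromone with a diazo enone side chain. Its ring A still needs the same C-prenylation, only earlier. The photolysis has to compete with the chromone chromophore, and the ketene meets three nucleophilic olefins. The route to A5 and A6 is clearly longer than that to 6 and 15.
- Comparison: the chosen plan offers short fragment syntheses and thermal, ionic steps throughout.

**Alternative 3:** Ring A is cut at C4a–C5. With Mg(OMe)2 the methylene of the open-chain triketo ester A8 would attack the terminal ester, and enolisation would give the acylphloroglucinol A7.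
- Merits: both prenyl groups are placed by C-alkylation of active methylenes without any regiochemical question. The symmetric ring A lets either ortho hydroxyl close ring C later. A7 is more advanced than 17 in that the prenyl groups are already present.
- Weak points: A8 holds four carbonyl groups and two alkylated positions and is hard to assemble and to keep. Lactonisation to pyrones and aldol closures compete with the wanted Claisen closure, which must take place at an ester hindered by an α-prenyl group. One carbon (C2) still has to be added, and the acetal on ring B must then be removed in acid beside four acid-sensitive olefins.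
- Comparison: the chosen plan relies on aromatic starting materials and on steps that each have close analogies, except the key step.

Key step: step 10

## Assumptions

- Compound 15 is drawn as its hydrogen-bonded Z enol; it equilibrates with the formyl tautomer, and the common enolate is the reacting species in step 10.
- 3-Chloro-3-methylbut-1-yne 11 and tert-butyl 2-methylbut-3-en-2-yl carbonate 19 are taken as purchased reagents.
- Isoflavone numbering is used for rings A and C; ring B positions are primed.

## Route

Step 1
Reactants: 1 phloroglucinol
Product: 2 3,5-bis(methoxymethoxy)phenol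
Conditions: MOMCl (2.1 equiv), i-Pr2NEt, DMF, 0 °C → rt
Reagents that add atoms: chloromethyl methyl ether, COCCl
Why: O-alkylation of the phenols to acetals; with two equivalents the bis-ether should be the main member of a statistical mixture, is separated by chromatography, and the mono-ether can be resubmitted.

Step 2
Reactants: 2 3,5-bis(methoxymethoxy)phenol
Product: 3 2-bromo-3,5-bis(methoxymethoxy)phenol
Conditions: NBS (1.0 equiv), i-Pr2NH (cat.), CH2Cl2, −78 → 0 °C
Reagents that add atoms: N-bromosuccinimide, O=C1CCC(=O)N1Br
Why: Electrophilic aromatic bromination; the amine-mediated variant delivers bromine ortho to the free hydroxyl, and the other site, between the two acetals, is the more hindered one. One equivalent at low temperature should limit double bromination.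

Step 3
Reactants: 3 2-bromo-3,5-bis(methoxymethoxy)phenol
Product: 6 3,5-bis(methoxymethoxy)-2-(trimethylsilyl)phenyl trifluoromethanesulfonate, via aryl trimethylsilyl ether 4 (not isolated), via lithium 2-silylphenoxide 5 (not isolated)
Conditions: HMDS, THF, 65 °C, then evaporation; n-BuLi, THF, −78 °C; PhNTf2, −78 °C → rt
Reagents that add atoms: hexamethyldisilazane, C[Si](C)(C)N[Si](C)(C)C; N-phenylbis(trifluoromethanesulfonimide), O=S(=O)(N(c1ccccc1)S(=O)(=O)C(F)(F)F)C(F)(F)F
Why: Standard one-pot route to ortho-silylaryl triflates: O-silylation, bromine–lithium exchange followed by 1,3 O→C silyl shift (retro-Brook rearrangement), then triflation of the phenoxide. Exchange at −78 °C is faster than lithiation next to the acetals, and PhNTf2 is chosen over Tf2O to spare the acetals.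

Step 4
Reactants: 7 2,4-dihydroxyphenylacetic acid
Product: 8 6-hydroxy-1-benzofuran-2(3H)-one
Conditions: TsOH·H2O (cat.), toluene, reflux, azeotropic removal of water
Reagents that add atoms: none
Why: Acid-catalysed lactonisation (intramolecular Fischer esterification); only the ortho hydroxyl can reach the acid, so the two phenols become different.

Step 5
Reactants: 8 6-hydroxy-1-benzofuran-2(3H)-one
Product: 9 2-oxo-2,3-dihydro-1-benzofuran-6-yl pivalate
Conditions: PivCl, pyridine, DMAP (cat.), CH2Cl2, 0 °C
Reagents that add atoms: pivaloyl chloride, CC(C)(C)C(Cl)=O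
Why: Acylation of the only free phenol; pyridine is too weak a base to enolise the lactone, so O-acylation at the lactone should not compete.

Step 6
Reactants: 9 2-oxo-2,3-dihydro-1-benzofuran-6-yl pivalate
Product: 10 methyl 2-[2-hydroxy-4-(pivaloyloxy)phenyl]acetate
Conditions: MeOH, H2SO4 (cat.), rt; NaHCO3 before concentration
Reagents that add atoms: methanol, CO
Why: Acid-catalysed transesterification opens the strained, unhindered aryl lactone far faster than the hindered pivalate; neutralising before concentration prevents relactonisation.

Step 7
Reactants: 10 methyl 2-[2-hydroxy-4-(pivaloyloxy)phenyl]acetate; 11 3-chloro-3-methylbut-1-yne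
Product: 12 methyl 2-[2-(2-methylbut-3-yn-2-yloxy)-4-(pivaloyloxy)phenyl]acetate
Conditions: CuCl2·2H2O (cat.), DBU, MeCN, 0 °C
Reagents that add atoms: none
Why: Copper-catalysed O-propargylation of a phenol with a tertiary propargylic chloride gives the 1,1-dimethylpropargyl aryl ether; DBU at 0 °C should leave both esters untouched, and the irreversible etherification outruns any relactonisation of the phenoxide.

Step 8
Reactants: 12 methyl 2-[2-(2-methylbut-3-yn-2-yloxy)-4-(pivaloyloxy)phenyl]acetate
Product: 13 methyl 2-[2,2-dimethyl-5-(pivaloyloxy)-2H-chromen-8-yl]acetate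
Conditions: o-xylene, 140 °C
Reagents that add atoms: none
Why: Thermal cascade of aromatic propargyl Claisen rearrangement, 1,5-hydrogen shift and oxa-6π electrocyclisation. The other ortho position carries the side chain, so the ring can only close onto the carbon between the two oxygens, which fixes the ring D regiochemistry.

Step 9
Reactants: 13 methyl 2-[2,2-dimethyl-5-(pivaloyloxy)-2H-chromen-8-yl]acetate; 14 methyl formate
Product: 15 methyl (2Z)-2-[2,2-dimethyl-5-(pivaloyloxy)-2H-chromen-8-yl]-3-hydroxyprop-2-enoate
Conditions: TiCl4, Et3N, CH2Cl2, 0 °C; aqueous work-up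
Reagents that add atoms: none
Why: Titanium-mediated crossed Claisen condensation (α-formylation) of the titanium enolate of the arylacetate with methyl formate. No free alkoxide is present, which protects the aryl pivalate, and the product settles as the chelated Z enol.

Step 10
Reactants: 6 3,5-bis(methoxymethoxy)-2-(trimethylsilyl)phenyl trifluoromethanesulfonate; 15 methyl (2Z)-2-[2,2-dimethyl-5-(pivaloyloxy)-2H-chromen-8-yl]-3-hydroxyprop-2-enoate
Product: 17 5,7-bis(methoxymethoxy)-3-[2,2-dimethyl-5-(pivaloyloxy)-2H-chromen-8-yl]-4H-chromen-4-one, via 3,5-bis(methoxymethoxy)benzyne 16 (not isolated)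
Conditions: CsF (4 equiv), 6 (1.6 equiv), THF, 65 °C
Reagents that add atoms: none
Why: Proposed new method: fluoride removes the silyl group of 6 and triflate leaves to give aryne 16; the cesium enolate of 15 adds through its formyl oxygen to the aryne carbon remote from the neighbouring methoxymethoxy group, and the aryl anion formed beside that group attacks the cis ester and expels methoxide. The closest known reaction type is the fluoride-induced annulation of arynes with methyl salicylates to xanthones, in which a phenoxide O-arylates the aryne and the aryl anion then undergoes intramolecular acyl substitution; here a hydrogen-bonded enol takes the place of the phenol. Ring C closes by a 6-exo-trig acyl substitution, the new bonds being O1–C8a and C4–C4a. No stereocentre is formed. Three selectivities are needed: the site of attack on the aryne, which the inductive distortion by the C5 oxygen directs to C8a so that charge develops at C4a; O- over C-arylation of the ambident enolate, favoured by the fully substituted enolate carbon with its ortho-substituted aryl group and by the loosely bound cesium ion; and a cis arrangement of aryloxy and ester groups, supplied by the Z enolate held by chelation. THF is used in place of acetonitrile so that the aryl anion is not protonated before it reaches the ester, and the excess of 6 takes up the methoxide set free, which protects the pivalate.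

Step 11
Reactants: 17 5,7-bis(methoxymethoxy)-3-[2,2-dimethyl-5-(pivaloyloxy)-2H-chromen-8-yl]-4H-chromen-4-one
Product: 18 5,7-dihydroxy-3-[2,2-dimethyl-5-(pivaloyloxy)-2H-chromen-8-yl]-4H-chromen-4-one
Conditions: HCl (3 M aq.), MeOH/THF, 45 °C
Reagents that add atoms: none
Why: Acid-catalysed acetal exchange with methanol removes both methoxymethyl groups; the hindered pivalate and the 2,2-dimethylchromene should tolerate dilute acid at this temperature.

Step 12
Reactants: 18 5,7-dihydroxy-3-[2,2-dimethyl-5-(pivaloyloxy)-2H-chromen-8-yl]-4H-chromen-4-one; 19 tert-butyl 2-methylbut-3-en-2-yl carbonate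
Product: 20 5-hydroxy-7-(2-methylbut-3-en-2-yloxy)-3-[2,2-dimethyl-5-(pivaloyloxy)-2H-chromen-8-yl]-4H-chromen-4-one
Conditions: Pd(PPh3)4 (5 mol %), THF, 0 °C → rt
Reagents that add atoms: none
Why: Tsuji–Trost O-allylation: the π-allylpalladium complex from the tertiary carbonate is attacked by the phenoxide at its more substituted end under kinetic control, giving the tertiary ether. Only the acidic C7 hydroxyl reacts, because the C5 hydroxyl is hydrogen-bonded to the C4 carbonyl.

Step 13
Reactants: 20 5-hydroxy-7-(2-methylbut-3-en-2-yloxy)-3-[2,2-dimethyl-5-(pivaloyloxy)-2H-chromen-8-yl]-4H-chromen-4-one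
Product: 21 5,7-dihydroxy-6-(3-methylbut-2-enyl)-3-[2,2-dimethyl-5-(pivaloyloxy)-2H-chromen-8-yl]-4H-chromen-4-one
Conditions: N,N-diethylaniline, 150 °C
Reagents that add atoms: none
Why: Aromatic Claisen rearrangement; the [3,3] shift turns the tertiary allyl ether into a 3-methylbut-2-enyl group on an ortho carbon, expected mainly at C6, the position favoured when the C5 hydroxyl is chelated. Delivery to C8 is equally useful, since the second cycle fills whichever position is left, and the basic solvent suppresses acid-induced loss of the allyl group.

Step 14
Reactants: 21 5,7-dihydroxy-6-(3-methylbut-2-enyl)-3-[2,2-dimethyl-5-(pivaloyloxy)-2H-chromen-8-yl]-4H-chromen-4-one; 19 tert-butyl 2-methylbut-3-en-2-yl carbonate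
Product: 22 5-hydroxy-6-(3-methylbut-2-enyl)-7-(2-methylbut-3-en-2-yloxy)-3-[2,2-dimethyl-5-(pivaloyloxy)-2H-chromen-8-yl]-4H-chromen-4-one
Conditions: Pd(PPh3)4 (5 mol %), THF, 0 °C → rt
Reagents that add atoms: none
Why: Second Tsuji–Trost O-allylation of the regenerated C7 hydroxyl; ortho-substituted phenols are competent nucleophiles, and the chelated C5 hydroxyl again stays free.

Step 15
Reactants: 22 5-hydroxy-6-(3-methylbut-2-enyl)-7-(2-methylbut-3-en-2-yloxy)-3-[2,2-dimethyl-5-(pivaloyloxy)-2H-chromen-8-yl]-4H-chromen-4-one
Product: 23 5,7-dihydroxy-6,8-bis(3-methylbut-2-enyl)-3-[2,2-dimethyl-5-(pivaloyloxy)-2H-chromen-8-yl]-4H-chromen-4-one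
Conditions: N,N-diethylaniline, 150 °C
Reagents that add atoms: none
Why: Second aromatic Claisen rearrangement; one ortho position is occupied, so the [3,3] shift can end only at the remaining one, and a shift to the substituted carbon is reversible.

Step 16
Reactants: 23 5,7-dihydroxy-6,8-bis(3-methylbut-2-enyl)-3-[2,2-dimethyl-5-(pivaloyloxy)-2H-chromen-8-yl]-4H-chromen-4-one
Product: 24 kanzonol L, 5,7-dihydroxy-3-(5-hydroxy-2,2-dimethyl-2H-chromen-8-yl)-6,8-bis(3-methylbut-2-enyl)-4H-chromen-4-one
Conditions: K2CO3, MeOH, rt; aq. NH4Cl
Reagents that add atoms: none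
Why: Base-mediated methanolysis (transesterification) of the aryl pivalate; the C7 phenoxide formed first makes ring C electron-rich and so protects C2 from methoxide, and no olefin is affected.

## Compound list

1 | phloroglucinol | Oc1cc(O)cc(O)c1 | starting material
2 | 3,5-bis(methoxymethoxy)phenol | COCOc1cc(O)cc(OCOC)c1 | intermediate
3 | 2-bromo-3,5-bis(methoxymethoxy)phenol | COCOc1cc(O)c(Br)c(OCOC)c1 | intermediate
4 | [2-bromo-3,5-bis(methoxymethoxy)phenoxy]trimethylsilane | COCOc1cc(O[Si](C)(C)C)c(Br)c(OCOC)c1 | intermediate (not isolated)
5 | lithium 3,5-bis(methoxymethoxy)-2-(trimethylsilyl)phenoxide | COCOc1cc([O-])c([Si](C)(C)C)c(OCOC)c1.[Li+] | intermediate (not isolated)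
6 | 3,5-bis(methoxymethoxy)-2-(trimethylsilyl)phenyl trifluoromethanesulfonate | COCOc1cc(OS(=O)(=O)C(F)(F)F)c([Si](C)(C)C)c(OCOC)c1 | intermediate
7 | 2,4-dihydroxyphenylacetic acid | OC(=O)Cc1ccc(O)cc1O | starting material
8 | 6-hydroxy-1-benzofuran-2(3H)-one | O=C1Cc2ccc(O)cc2O1 | intermediate
9 | 2-oxo-2,3-dihydro-1-benzofuran-6-yl pivalate | CC(C)(C)C(=O)Oc1ccc2CC(=O)Oc2c1 | intermediate
10 | methyl 2-[2-hydroxy-4-(pivaloyloxy)phenyl]acetate | COC(=O)Cc1ccc(OC(=O)C(C)(C)C)cc1O | intermediate
11 | 3-chloro-3-methylbut-1-yne | C#CC(C)(C)Cl | starting material
12 | methyl 2-[2-(2-methylbut-3-yn-2-yloxy)-4-(pivaloyloxy)phenyl]acetate | COC(=O)Cc1ccc(OC(=O)C(C)(C)C)cc1OC(C)(C)C#C | intermediate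
13 | methyl 2-[2,2-dimethyl-5-(pivaloyloxy)-2H-chromen-8-yl]acetate | COC(=O)Cc1ccc(OC(=O)C(C)(C)C)c2c1OC(C)(C)C=C2 | intermediate
14 | methyl formate | COC=O | starting material
15 | methyl (2Z)-2-[2,2-dimethyl-5-(pivaloyloxy)-2H-chromen-8-yl]-3-hydroxyprop-2-enoate | COC(=O)/C(=C\O)c1ccc(OC(=O)C(C)(C)C)c2c1OC(C)(C)C=C2 | intermediate
16 | 3,5-bis(methoxymethoxy)benzyne | COCOC1=CC(OCOC)=CC#C1 | intermediate (not isolated)
17 | 5,7-bis(methoxymethoxy)-3-[2,2-dimethyl-5-(pivaloyloxy)-2H-chromen-8-yl]-4H-chromen-4-one | COCOc1cc(OCOC)c2c(c1)occ(-c1ccc(OC(=O)C(C)(C)C)c3c1OC(C)(C)C=C3)c2=O | intermediate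
18 | 5,7-dihydroxy-3-[2,2-dimethyl-5-(pivaloyloxy)-2H-chromen-8-yl]-4H-chromen-4-one | Oc1cc(O)c2c(c1)occ(-c1ccc(OC(=O)C(C)(C)C)c3c1OC(C)(C)C=C3)c2=O | intermediate
19 | tert-butyl 2-methylbut-3-en-2-yl carbonate | C=CC(C)(C)OC(=O)OC(C)(C)C | starting material
20 | 5-hydroxy-7-(2-methylbut-3-en-2-yloxy)-3-[2,2-dimethyl-5-(pivaloyloxy)-2H-chromen-8-yl]-4H-chromen-4-one | C=CC(C)(C)Oc1cc(O)c2c(c1)occ(-c1ccc(OC(=O)C(C)(C)C)c3c1OC(C)(C)C=C3)c2=O | intermediate
21 | 5,7-dihydroxy-6-(3-methylbut-2-enyl)-3-[2,2-dimethyl-5-(pivaloyloxy)-2H-chromen-8-yl]-4H-chromen-4-one | CC(C)=CCc1c(O)cc2occ(-c3ccc(OC(=O)C(C)(C)C)c4c3OC(C)(C)C=C4)c(=O)c2c1O | intermediate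
22 | 5-hydroxy-6-(3-methylbut-2-enyl)-7-(2-methylbut-3-en-2-yloxy)-3-[2,2-dimethyl-5-(pivaloyloxy)-2H-chromen-8-yl]-4H-chromen-4-one | CC(C)=CCc1c(OC(C)(C)C=C)cc2occ(-c3ccc(OC(=O)C(C)(C)C)c4c3OC(C)(C)C=C4)c(=O)c2c1O | intermediate
23 | 5,7-dihydroxy-6,8-bis(3-methylbut-2-enyl)-3-[2,2-dimethyl-5-(pivaloyloxy)-2H-chromen-8-yl]-4H-chromen-4-one | CC(C)=CCc1c(O)c(CC=C(C)C)c2occ(-c3ccc(OC(=O)C(C)(C)C)c4c3OC(C)(C)C=C4)c(=O)c2c1O | intermediate
24 | kanzonol L | CC(C)=CCc1c(O)c(CC=C(C)C)c2occ(-c3ccc(O)c4c3OC(C)(C)C=C4)c(=O)c2c1O | target

## Step count and risks

Total: 16 steps. Longest linear sequence: 13 steps (7 to 24 through steps 4–16); the aryne branch (1 to 6) adds 3 steps.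

**Step 10 (key step, new method).**
- What may go wrong: C-arylation of the ambident enolate followed by attack of the aryl anion on the formyl group (net insertion into a C–C bond); protonation of the aryl anion before it reaches the ester; or O-arylation from an enolate geometry that keeps ester and aryloxy group apart. Arynes are soft electrophiles, enolates of 1,3-dicarbonyl compounds are known to react at carbon, and fluoride-generated HF is a proton source. Preforming the sodium enolate would remove the proton source but not the first or third problem.
- Fallback, by known reactions, from 13 and 6, returning at 17: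
  - The methyl ester of 13 is cleaved with Me3SnOH in 1,2-dichloroethane to [2,2-dimethyl-5-(pivaloyloxy)-2H-chromen-8-yl]acetic acid F1.
  - F1 and 6 with CsF in hot THF undergo the known insertion of an aryne into the C–O bond of a carboxylic acid (carboxylate O-arylation, acyl shift to the adjacent carbon), giving the ortho-hydroxyaryl ketone 1-[2-hydroxy-4,6-bis(methoxymethoxy)phenyl]-2-[2,2-dimethyl-5-(pivaloyloxy)-2H-chromen-8-yl]ethanone F2.
  - N,N-dimethylformamide dimethyl acetal then adds C2 and closes ring C to 17 in the classical deoxybenzoin manner.

**Step 9.**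
- What may go wrong: ionisation or oligomerisation at the electron-rich chromene double bond under TiCl4, or incomplete enolisation of the hindered arylacetate.
- Fallback from 13, returning at 15: heating 13 with tert-butoxybis(dimethylamino)methane gives the enamino ester methyl (2E)-3-(dimethylamino)-2-[2,2-dimethyl-5-(pivaloyloxy)-2H-chromen-8-yl]prop-2-enoate F3, and brief hydrolysis with dilute aqueous HCl in THF releases 15.

**Step 2.**
- What may go wrong: bromination para to the hydroxyl (between the two acetals) or double bromination, since every free ring position is activated by three oxygens.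
- Fallback from 2, returning at 6 and bypassing 3, 4 and 5; the site is set here by directed metalation and not by electrophilic substitution:
  - Isopropyl isocyanate converts 2 into 3,5-bis(methoxymethoxy)phenyl N-isopropylcarbamate F4.
  - In-situ N-silylation (TBSOTf, TMEDA), ortho-lithiation with n-BuLi at −78 °C and quenching with TMSCl give 3,5-bis(methoxymethoxy)-2-(trimethylsilyl)phenyl N-isopropylcarbamate F5.
  - Diethylamine and DBU cleave the carbamate to 3,5-bis(methoxymethoxy)-2-(trimethylsilyl)phenol F6, which PhNTf2 triflates in the same flask to 6.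

**Step 13 (the same concern applies to step 15).**
- What may go wrong: loss of the tertiary allyl group by ionisation and elimination in place of the [3,3] shift, and a sluggish second shift to C8, where chelation of the C5 hydroxyl lowers the double-bond character of C7–C8.
- Fallback from 18, returning at 23 and bypassing 20, 21 and 22: N-iodosuccinimide in DMF iodinates the phloroglucinol ring twice to 5,7-dihydroxy-6,8-diiodo-3-[2,2-dimethyl-5-(pivaloyloxy)-2H-chromen-8-yl]-4H-chromen-4-one F7, and a double Stille coupling with tributyl(3-methylbut-2-enyl)stannane and Pd(PPh3)4 in DMF at 90 °C installs both prenyl groups to give 23.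

## Further compounds

F1 | step 10 | [2,2-dimethyl-5-(pivaloyloxy)-2H-chromen-8-yl]acetic acid | OC(=O)Cc1ccc(OC(=O)C(C)(C)C)c2c1OC(C)(C)C=C2
F2 | step 10 | 1-[2-hydroxy-4,6-bis(methoxymethoxy)phenyl]-2-[2,2-dimethyl-5-(pivaloyloxy)-2H-chromen-8-yl]ethanone | COCOc1cc(O)c(C(=O)Cc2ccc(OC(=O)C(C)(C)C)c3c2OC(C)(C)C=C3)c(OCOC)c1
F3 | step 9 | methyl (2E)-3-(dimethylamino)-2-[2,2-dimethyl-5-(pivaloyloxy)-2H-chromen-8-yl]prop-2-enoate | COC(=O)/C(=C/N(C)C)c1ccc(OC(=O)C(C)(C)C)c2c1OC(C)(C)C=C2
F4 | step 2 | 3,5-bis(methoxymethoxy)phenyl N-isopropylcarbamate | CC(C)NC(=O)Oc1cc(OCOC)cc(OCOC)c1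
F5 | step 2 | 3,5-bis(methoxymethoxy)-2-(trimethylsilyl)phenyl N-isopropylcarbamate | CC(C)NC(=O)Oc1cc(OCOC)cc(OCOC)c1[Si](C)(C)C
F6 | step 2 | 3,5-bis(methoxymethoxy)-2-(trimethylsilyl)phenol | COCOc1cc(O)c([Si](C)(C)C)c(OCOC)c1
F7 | step 13 | 5,7-dihydroxy-6,8-diiodo-3-[2,2-dimethyl-5-(pivaloyloxy)-2H-chromen-8-yl]-4H-chromen-4-one | Oc1c(I)c(O)c2c(c1I)occ(-c1ccc(OC(=O)C(C)(C)C)c3c1OC(C)(C)C=C3)c2=O
A1 | alternative 1 | methyl 2,2-dimethyl-5-(triisopropylsilyloxy)-2H-chromene-8-carboxylate | COC(=O)c1ccc(O[Si](C(C)C)(C(C)C)C(C)C)c2c1OC(C)(C)C=C2
A2 | alternative 1 | methyl 2,2-dimethyl-5-oxo-2H,5H-pyrano[4,3-b]pyran-8-carboxylate | COC(=O)C1=COC(=O)C2=C1OC(C)(C)C=C2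
A3 | alternative 1 | (triisopropylsilyloxy)ethyne | C#CO[Si](C(C)C)(C(C)C)C(C)C
A4 | alternative 2 | 3-[2-hydroxy-3-(3-methylbut-2-enyl)-4-(triisopropylsilyloxy)phenyl]-5,7-bis(methoxymethoxy)-6,8-bis(3-methylbut-2-enyl)chromen-4-one | CC(C)=CCc1c(O)c(-c2coc3c(CC=C(C)C)c(OCOC)c(CC=C(C)C)c(OCOC)c3c2=O)ccc1O[Si](C(C)C)(C(C)C)C(C)C
A5 | alternative 2 | (3E)-1-diazo-4-[5,7-bis(methoxymethoxy)-6,8-bis(3-methylbut-2-enyl)-4-oxo-4H-chromen-3-yl]but-3-en-2-one | [N-]=[N+]=CC(=O)/C=C/c1coc2c(CC=C(C)C)c(OCOC)c(CC=C(C)C)c(OCOC)c2c1=O
A6 | alternative 2 | triisopropyl[(5-methylhex-4-en-1-yn-1-yl)oxy]silane | CC(C)=CCC#CO[Si](C(C)C)(C(C)C)C(C)C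
A7 | alternative 3 | 2-[5-(methoxymethoxy)-2,2-dimethyl-2H-chromen-8-yl]-1-[2,4,6-trihydroxy-3,5-bis(3-methylbut-2-enyl)phenyl]ethanone | CC(C)=CCc1c(O)c(CC=C(C)C)c(O)c(C(=O)Cc2ccc(OCOC)c3c2OC(C)(C)C=C3)c1O
A8 | alternative 3 | methyl 8-[5-(methoxymethoxy)-2,2-dimethyl-2H-chromen-8-yl]-2,4-bis(3-methylbut-2-enyl)-3,5,7-trioxooctanoate (mixture of diastereomers and enol forms) | COC(=O)C(CC=C(C)C)C(=O)C(CC=C(C)C)C(=O)CC(=O)Cc1ccc(OCOC)c2c1OC(C)(C)C=C2
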